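(The data were computed with made-up constants.)

The noon run offers a constant, and two chemists read different ones from it.

the same everywhere: gas 14 mM (held)
- noon: electrophile 0.80 M (fed, over 3.0 min); run made earlier; the fed solution adds 0.20 times the starting volume
- flask: electrophile 0.40 M (fed, over 3.0 min); the fed solution adds 0.20 times the starting volume; time 15 min

- noon (time / min: electrophile / %, product / %): 0.500: 16.1, 0.8; 1.50: 48.4, 1.9; 3.00: 96.7, 2.8; 5.00: 93.4, 5.9

(readings scatter by 0.5 percentage points)

- amounts are per litre of the starting volume; all of the dose is in the solution fed
- the analysis behind the earlier runs scatters by 0.5 percentage points, standard deviation
- at the start none of the gas is in solution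
- percentages count the whole charge, also what has not yet gone in
- the earlier runs do not show how much of nucleophile is bound; that part of a forecast is a guess

- part of the electrophile that has reacted at 15 min
- share of the unused nucleophile that is free and not bound as protonated nucleophile, at 15 min

The first chemist takes gas uptake as the rate-limiting step, so a fixed amount reacts each minute. Her constant is the mean slope, the fraction of the noon charge turned into product per minute, 0.0118 min⁻¹. She replaces the curve by this mean.

The second chemist holds that the rate follows electrophile, so a fixed fraction reacts each minute. With the dose counted at its mean time, the same reading gives him 0.0174 min⁻¹.

Now check the error of each. At 1.50 min her line gives 1.77%. His curve, which starts as the square of time, gives 0.652%. The reading is 1.9%. Her line misses by 0.74 percentage points at 3.00 min, and his miss at 1.50 min is larger. His miss is 1.2 points and the scatter is 0.5 points, so I side with her.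

In the flask the charge is half the noon charge, so her slope counts twice as much of it. My reckoning for 15 min is therefore 35.4% reacted. His view gives 20.9%. The readings do not show binding, so the free share stays a guess.

The forecast says 34% reacted and 50% free, on the ground “So the rate hardly depends on electrophile concentration.”

The flask gives 36.3% reacted, 0.9 points above my line and 15 points above his figure. Its free share is 0.994%.

    acid set free → by-product carried off (k = 0.0120 min⁻¹)
    gas ⇌ nucleophile, rate k2*(csat - [nucleophile]) (kL = 1.10 min⁻¹)
    nucleophile + acid set free ⇌ protonated nucleophile, settled at all times (K = 3600 L mol⁻¹)
    electrophile + nucleophile → acid set free + product (k = 41.0 L mol⁻¹ min⁻¹)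

In the neighbour flask, charged with 0.10 M electrophile, the same slope gives 142% at 15 min, more than the charge. The line reaches the whole charge at 10.6 min, so it must bend. The neighbour flask gives 91.0% reacted, with 9.03% electrophile left. That falls 51 points short of the line, and the second chemist's view, a rate that follows electrophile, has its region in such a tail. Free nucleophile in the neighbour flask stands at 0.00829 M at 15.0 min, higher than the 9.10 × 10⁻⁴ M of the flask at that time, and its free share is 10.2%.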